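**Retrosynthetic overview**
- The target, read as robinetinidol-(4β→8)-epigallocatechin 3-O-gallate, is unmasked last from a dodeca-O-benzyl, upper-3-O-silyl dimer by desilylation and hydrogenolysis.
- Lower ring C is cut across O1–C2 and C3–C4 as a hetero-Diels–Alder reaction. The enabling feature is that the lower C4 is a bare CH2 on ring A ortho to the ring oxygen O1, so C4=C4a–C8a=O1 can exist as an o-quinone methide, while C2 and C3 carry ring B and the galloyloxy group cis, which are the two ends of a (Z)-enol gallate.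
- The (Z)-enol gallate comes in one step from an aryl alkyne and the protected gallic acid; the methide precursor comes from ortho-formylation and reduction of a phenol.
- The interflavan C4–C8 bond is made by adding the lithiated lower ring A to the 4-ketone of the upper unit, and acid/stannane deoxygenation then sets the 3,4-cis (4β) centre.
- Ring order: upper rings A, C and B come from chiral-pool (+)-dihydrorobinetin, lower ring A is attached next, and lower ring C is closed last, carrying in ring B and the gallate.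

Key step: step 10

Remark: the SMILES is read as upper unit 2R,3S,4R (2,3-trans, 3,4-cis) and lower unit 2R,3R (2,3-cis).
Remark: (+)-dihydrorobinetin (2R,3R) is taken as a purchasable chiral-pool material.
Remark: the chiral acid in step 10 is used as the enantiomer that delivers the 2R,3R ring.

Step 1
Reactants: 1 (+)-dihydrorobinetin
Product: 2 7,3',4',5'-tetra-O-benzyl-dihydrorobinetin
Conditions: BnBr (4.4 equiv), K2CO3, DMF, rt, argon
Reagents that add atoms: benzyl bromide, BrCc1ccccc1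
Why: Williamson etherification under mild carbonate conditions alkylates the four acidic phenols and should leave the less acidic 3-OH and the C2/C3 stereocentres untouched.

Step 2
Reactants: 2 tetra-O-benzyl-dihydrorobinetin
Product: 3 3-O-TBS-tetra-O-benzyl-dihydrorobinetin
Conditions: TBSOTf, 2,6-lutidine, CH2Cl2, 0 °C
Reagents that add atoms: tert-butyldimethylsilyl trifluoromethanesulfonate, CC(C)(C)[Si](C)(C)OS(=O)(=O)C(F)(F)F
Why: Silylation of the hindered α-hydroxy ketone with the silyl triflate under non-enolising conditions installs a bulky 3-O group that will later shield the β face of C4.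

Step 3
Reactants: 4 3,5-bis(benzyloxy)phenol
Product: 5 1,3-bis(benzyloxy)-5-(methoxymethoxy)benzene
Conditions: MOMCl, i-Pr2NEt, CH2Cl2, 0 °C to rt
Reagents that add atoms: chloromethyl methyl ether, COCCl
Why: O-alkylation of the phenol gives an acetal ether that is the strongest metalation-directing group on the ring and is later lost in acid.

Step 4
Reactants: 5 1,3-bis(benzyloxy)-5-(methoxymethoxy)benzene; 3 3-O-TBS-tetra-O-benzyl-dihydrorobinetin
Product: 7 C4 tertiary carbinol of the coupled upper unit (C4 epimers not distinguished), via aryllithium 6 (not isolated)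
Conditions: 5 (1.5 equiv), n-BuLi, THF, 0 °C; then 3, −78 to −40 °C; H2O quench
Reagents that add atoms: none
Why: Directed ortho-lithiation between the MOM ether and a benzyloxy group followed by 1,2-addition of the aryllithium to the 4-ketone forms the interflavan C–C bond at the future C8, the regiochemistry being fixed by the site of the metal and the configuration of the new carbinol carbon being irrelevant because it is ionised in step 5.

Step 5
Reactants: 7 C4 tertiary carbinol
Product: 9 3,5-bis(benzyloxy)-2-(flavan-4-yl)phenol with 2R,3S,4R upper unit, via reduced MOM ether 8 (not isolated)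
Conditions: Bu3SnH (3 equiv), CF3CO2H, CH2Cl2, 0 °C to rt
Reagents that add atoms: none
Why: In this ionic deoxygenation the acid ionises the carbinol to a C4 cation stabilised by O1, the 7-benzyloxy group and the trioxygenated ring, the stannane should deliver hydride to the α face anti to the 3-silyloxy group so that the aryl ring ends β (3,4-cis, 4R), and the same acid cleaves the aryl MOM ether.

Step 6
Reactants: 9 3,5-bis(benzyloxy)-2-(flavan-4-yl)phenol
Product: 10 4,6-bis(benzyloxy)-2-hydroxy-3-(flavan-4-yl)benzaldehyde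
Conditions: MgCl2, Et3N, paraformaldehyde, THF, reflux; dilute HCl work-up
Reagents that add atoms: formaldehyde (from paraformaldehyde), C=O
Why: Casnati–Skattebøl ortho-formylation through the magnesium phenoxide is specific for the position ortho to the free phenol, and the only such position left is the future C4a.

Step 7
Reactants: 10 salicylaldehyde
Product: 11 3,5-bis(benzyloxy)-2-(hydroxymethyl)-6-(flavan-4-yl)phenol
Conditions: NaBH4, THF/MeOH, 0 °C; neutral work-up, used crude
Reagents that add atoms: none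
Why: Borohydride reduction of the aldehyde gives the salicyl alcohol that is the dehydration precursor of the o-quinone methide.

Step 8
Reactants: 12 3,4,5-tris(benzyloxy)benzaldehyde
Product: 13 1,2,3-tris(benzyloxy)-5-ethynylbenzene
Conditions: dimethyl (1-diazo-2-oxopropyl)phosphonate, K2CO3, MeOH/THF, rt
Reagents that add atoms: dimethyl (1-diazo-2-oxopropyl)phosphonate (Ohira–Bestmann reagent), COP(=O)(OC)C(=[N+]=[N-])C(C)=O
Why: Ohira–Bestmann (Seyferth–Gilbert) homologation converts the aryl aldehyde into the terminal alkyne under conditions that tolerate benzyl ethers.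

Step 9
Reactants: 13 1,2,3-tris(benzyloxy)-5-ethynylbenzene; 14 3,4,5-tris(benzyloxy)benzoic acid
Product: 15 (Z)-2-[3,4,5-tris(benzyloxy)phenyl]ethenyl 3,4,5-tris(benzyloxy)benzoate
Conditions: Ru(η3-CH2C(CH3)CH2)2(Ph2P(CH2)4PPh2) (5 mol %), toluene, 65 °C
Reagents that add atoms: none
Why: Ruthenium-catalysed anti-Markovnikov hydro-acyloxylation of a terminal aryl alkyne through a vinylidene complex should give the (Z)-enol ester, fixing the alkene geometry that becomes the 2,3-cis relation.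

Step 10
Reactants: 11 salicyl alcohol; 15 (Z)-enol gallate
Product: 17 fully protected dimer (upper 3-O-TBS; twelve benzyl ethers; lower ring 2R,3R), via o-quinone methide 16 (not isolated)
Conditions: 15 (3 equiv), the appropriate enantiomer of 3,3'-bis(2,4,6-triisopropylphenyl)-1,1'-bi-2-naphthol N-triflylphosphoramide (10 mol %), 5 Å molecular sieves, toluene, 0 °C to rt, 11 added over 6 h
Reagents that add atoms: none
Why: Proposed new method: the acid dehydrates the electron-rich salicyl alcohol to the o-quinone methide 16 (C4=C4a–C8a=O1), which stays hydrogen-bonded to the chiral phosphoramide and undergoes an inverse-electron-demand hetero-Diels–Alder reaction with the styrene-type enol ester 15, the C4–C3 bond running ahead and the O1–C2 bond closing the ring. The closest known reactions are the thermal o-quinone methide/styrene route to flavans and the chiral N-triflylphosphoramide-catalysed [4+2] of methide-aryl-substituted o-quinone methides with styrenes, neither of which has been shown for an unsubstituted methide or a β-acyloxystyrene. Ring C of the lower unit closes by [4+2] cycloaddition, in its polar limit a 6-exo-trig attack of O1 on the benzylic C2. C2 and C3 are set together: their cis relation comes from the Z geometry of 15 through suprafacial addition, and their absolute sense (2R,3R) should come from the chiral acid bound at O1, which selects the enantioface of the dienophile while the upper unit acts as a bystander. The step needs regioselectivity (methylene to the ester-bearing carbon, O1 to the benzylic carbon), secured by the benzylic polarisation of 15 through its para-benzyloxy group; it needs the 4→8 rather than the 4→6 ring, secured because O1 is the only free phenol flanking the methylene (O5 and O7 are benzyl ethers); and it needs cycloaddition to outrun self-alkylation at C6, secured by slow addition of 11 into excess 15.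

Step 11
Reactants: 17 fully protected dimer
Product: 18 dodeca-O-benzyl robinetinidol-(4β→8)-epigallocatechin 3-O-gallate
Conditions: HF·pyridine, THF/pyridine, 0 °C to rt
Reagents that add atoms: none
Why: Fluoride-driven cleavage of the silyl ether under buffered conditions frees the upper 3-OH without ester cleavage or acyl migration.

Step 12
Reactants: 18 dodeca-O-benzyl dimer
Product: 19 robinetinidol-(4β→8)-epigallocatechin 3-O-gallate (target)
Conditions: H2 (1 atm), Pd(OH)2/C, THF/MeOH, rt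
Reagents that add atoms: none
Why: Hydrogenolysis of the twelve aryl benzyl ethers should proceed without touching the ester, the benzylic C2–O1 bonds or the C4–aryl bond, and no stereocentre is affected.

**Compound list**
1 | (+)-dihydrorobinetin, (2R,3R)-3,7-dihydroxy-2-(3,4,5-trihydroxyphenyl)chroman-4-one | O=C1c2ccc(O)cc2O[C@H](c2cc(O)c(O)c(O)c2)[C@H]1O | starting material
2 | (2R,3R)-7-(benzyloxy)-3-hydroxy-2-[3,4,5-tris(benzyloxy)phenyl]chroman-4-one | O=C1c2ccc(OCc3ccccc3)cc2O[C@H](c2cc(OCc3ccccc3)c(OCc3ccccc3)c(OCc3ccccc3)c2)[C@H]1O | intermediate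
3 | (2R,3R)-7-(benzyloxy)-3-[(tert-butyldimethylsilyl)oxy]-2-[3,4,5-tris(benzyloxy)phenyl]chroman-4-one | O=C1c2ccc(OCc3ccccc3)cc2O[C@H](c2cc(OCc3ccccc3)c(OCc3ccccc3)c(OCc3ccccc3)c2)[C@H]1O[Si](C)(C)C(C)(C)C | intermediate
4 | 3,5-bis(benzyloxy)phenol | Oc1cc(OCc2ccccc2)cc(OCc2ccccc2)c1 | starting material
5 | 1,3-bis(benzyloxy)-5-(methoxymethoxy)benzene | COCOc1cc(OCc2ccccc2)cc(OCc2ccccc2)c1 | intermediate
6 | [2,4-bis(benzyloxy)-6-(methoxymethoxy)phenyl]lithium | [Li]c1c(OCOC)cc(OCc2ccccc2)cc1OCc1ccccc1 | intermediate (not isolated)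
7 | (2R,3R)-7-(benzyloxy)-4-[2,4-bis(benzyloxy)-6-(methoxymethoxy)phenyl]-3-[(tert-butyldimethylsilyl)oxy]-2-[3,4,5-tris(benzyloxy)phenyl]chroman-4-ol, C4 epimers not distinguished | COCOc1cc(OCc2ccccc2)cc(OCc2ccccc2)c1C1(O)c2ccc(OCc3ccccc3)cc2O[C@H](c2cc(OCc3ccccc3)c(OCc3ccccc3)c(OCc3ccccc3)c2)[C@H]1O[Si](C)(C)C(C)(C)C | intermediate
8 | (2R,3S,4R)-7-(benzyloxy)-4-[2,4-bis(benzyloxy)-6-(methoxymethoxy)phenyl]-3-[(tert-butyldimethylsilyl)oxy]-2-[3,4,5-tris(benzyloxy)phenyl]chroman (2,3-trans, 3,4-cis) | COCOc1cc(OCc2ccccc2)cc(OCc2ccccc2)c1[C@H]1c2ccc(OCc3ccccc3)cc2O[C@H](c2cc(OCc3ccccc3)c(OCc3ccccc3)c(OCc3ccccc3)c2)[C@H]1O[Si](C)(C)C(C)(C)C | intermediate (not isolated)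
9 | 3,5-bis(benzyloxy)-2-{(2R,3S,4R)-7-(benzyloxy)-3-[(tert-butyldimethylsilyl)oxy]-2-[3,4,5-tris(benzyloxy)phenyl]chroman-4-yl}phenol | Oc1cc(OCc2ccccc2)cc(OCc2ccccc2)c1[C@H]1c2ccc(OCc3ccccc3)cc2O[C@H](c2cc(OCc3ccccc3)c(OCc3ccccc3)c(OCc3ccccc3)c2)[C@H]1O[Si](C)(C)C(C)(C)C | intermediate
10 | 4,6-bis(benzyloxy)-2-hydroxy-3-{(2R,3S,4R)-7-(benzyloxy)-3-[(tert-butyldimethylsilyl)oxy]-2-[3,4,5-tris(benzyloxy)phenyl]chroman-4-yl}benzaldehyde | Oc1c(C=O)c(OCc2ccccc2)cc(OCc2ccccc2)c1[C@H]1c2ccc(OCc3ccccc3)cc2O[C@H](c2cc(OCc3ccccc3)c(OCc3ccccc3)c(OCc3ccccc3)c2)[C@H]1O[Si](C)(C)C(C)(C)C | intermediate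
11 | 3,5-bis(benzyloxy)-2-(hydroxymethyl)-6-{(2R,3S,4R)-7-(benzyloxy)-3-[(tert-butyldimethylsilyl)oxy]-2-[3,4,5-tris(benzyloxy)phenyl]chroman-4-yl}phenol | Oc1c(CO)c(OCc2ccccc2)cc(OCc2ccccc2)c1[C@H]1c2ccc(OCc3ccccc3)cc2O[C@H](c2cc(OCc3ccccc3)c(OCc3ccccc3)c(OCc3ccccc3)c2)[C@H]1O[Si](C)(C)C(C)(C)C | intermediate
12 | 3,4,5-tris(benzyloxy)benzaldehyde | O=Cc1cc(OCc2ccccc2)c(OCc2ccccc2)c(OCc2ccccc2)c1 | starting material
13 | 1,2,3-tris(benzyloxy)-5-ethynylbenzene | C#Cc1cc(OCc2ccccc2)c(OCc2ccccc2)c(OCc2ccccc2)c1 | intermediate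
14 | 3,4,5-tris(benzyloxy)benzoic acid | OC(=O)c1cc(OCc2ccccc2)c(OCc2ccccc2)c(OCc2ccccc2)c1 | starting material
15 | (Z)-2-[3,4,5-tris(benzyloxy)phenyl]ethenyl 3,4,5-tris(benzyloxy)benzoate | O=C(O/C=C\c1cc(OCc2ccccc2)c(OCc2ccccc2)c(OCc2ccccc2)c1)c1cc(OCc2ccccc2)c(OCc2ccccc2)c(OCc2ccccc2)c1 | intermediate
16 | 3,5-bis(benzyloxy)-6-methylidene-2-{(2R,3S,4R)-7-(benzyloxy)-3-[(tert-butyldimethylsilyl)oxy]-2-[3,4,5-tris(benzyloxy)phenyl]chroman-4-yl}cyclohexa-2,4-dien-1-one (o-quinone methide) | C=C1C(=O)C([C@H]2c3ccc(OCc4ccccc4)cc3O[C@H](c3cc(OCc4ccccc4)c(OCc4ccccc4)c(OCc4ccccc4)c3)[C@H]2O[Si](C)(C)C(C)(C)C)=C(OCc2ccccc2)C=C1OCc1ccccc1 | intermediate (not isolated)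
17 | upper-3-O-TBS dodeca-O-benzyl robinetinidol-(4β→8)-epigallocatechin 3-O-gallate (upper 2R,3S,4R; lower 2R,3R) | O=C(O[C@@H]1Cc2c(OCc3ccccc3)cc(OCc3ccccc3)c([C@H]3c4ccc(OCc5ccccc5)cc4O[C@H](c4cc(OCc5ccccc5)c(OCc5ccccc5)c(OCc5ccccc5)c4)[C@H]3O[Si](C)(C)C(C)(C)C)c2O[C@@H]1c1cc(OCc2ccccc2)c(OCc2ccccc2)c(OCc2ccccc2)c1)c1cc(OCc2ccccc2)c(OCc2ccccc2)c(OCc2ccccc2)c1 | intermediate
18 | dodeca-O-benzyl robinetinidol-(4β→8)-epigallocatechin 3-O-gallate | O=C(O[C@@H]1Cc2c(OCc3ccccc3)cc(OCc3ccccc3)c([C@H]3c4ccc(OCc5ccccc5)cc4O[C@H](c4cc(OCc5ccccc5)c(OCc5ccccc5)c(OCc5ccccc5)c4)[C@H]3O)c2O[C@@H]1c1cc(OCc2ccccc2)c(OCc2ccccc2)c(OCc2ccccc2)c1)c1cc(OCc2ccccc2)c(OCc2ccccc2)c(OCc2ccccc2)c1 | intermediate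
19 | robinetinidol-(4β→8)-epigallocatechin 3-O-gallate (upper 2R,3S,4R; lower 2R,3R) | O=C(O[C@@H]1Cc2c(O)cc(O)c([C@H]3c4ccc(O)cc4O[C@H](c4cc(O)c(O)c(O)c4)[C@H]3O)c2O[C@@H]1c1cc(O)c(O)c(O)c1)c1cc(O)c(O)c(O)c1 | target

Total step count: 12. Longest linear sequence: 9 (steps 1, 2, 4, 5, 6, 7, 10, 11, 12).

**Steps most likely to fail**

Step 10. The acid may discriminate the two faces of the dienophile poorly in the presence of the bulky C8 substituent. The cis relation may erode if the cycloaddition turns stepwise and the gallate carbonyl captures the benzylic cation. The methide may also alkylate C6 of a second molecule. The fallback uses only known reaction types, sets out from ketone 3 and returns at 17; it takes the lower unit intact from the chiral pool. Commercial (−)-epigallocatechin is benzylated on its five phenols (BnBr, K2CO3, DMF) to penta-O-benzyl-epigallocatechin F1, brominated at C8 (NBS, CH2Cl2, −78 °C) to the 8-bromide F2, and silylated (TESCl, imidazole) to the 3-O-triethylsilyl ether F3. Bromine–lithium exchange (t-BuLi, THF, −78 °C) and addition to 3 give the tertiary carbinol F4. Bu3SnH/CF3CO2H then reduces C4 as in step 5 and strips the labile triethylsilyl group, giving the lower-3-hydroxy dimer F5. Steglich esterification of F5 with acid 14 (DCC, DMAP) gives 17.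

Step 5. Hydride may be delivered to the wrong face of the C4 cation, or the acid may remove the silyl ether before reduction and so lose the shielding group. The fallback sets out from 2 and returns at 9; it reverses the order to hydride first, aryl second. Ketone 2 is reduced (NaBH4, THF/MeOH) to the flavan-3,4-diol F6. Acid-promoted Friedel–Crafts condensation of F6 with excess phenol 4 (BF3·OEt2, CH2Cl2, low temperature) should give both C4 epimers of the ortho-linked adduct, as 5-deoxy flavan-3,4-diols generally do. The 3,4-cis isomer F7 is separated by chromatography. Bis-silylation (TBSOTf, 2,6-lutidine) gives F8, and K2CO3/MeOH cleaves only the aryl silyl ether to return 9.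

Step 4. Lithiation may occur between the two benzyloxy groups or at a benzylic CH2, and excess base may deprotonate ketone 3 instead of the aryllithium adding to it. The fallback sets out from 4 and returns at 7; it generates the nucleophile by halogen–metal exchange on a regiodefined bromide. Amine-catalysed ortho-bromination of 4 (NBS, catalytic i-Pr2NH, CH2Cl2, −78 °C) gives 2-bromo-3,5-bis(benzyloxy)phenol F9, and MOMCl/i-Pr2NEt gives the bromide F10. Bromine–lithium exchange (t-BuLi, THF, −78 °C) then generates aryllithium 6 regiospecifically and without excess alkyllithium before 3 is added, giving 7.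

Further compounds
F1 | step 10 | penta-O-benzyl-(−)-epigallocatechin, (2R,3R)-5,7-bis(benzyloxy)-2-[3,4,5-tris(benzyloxy)phenyl]chroman-3-ol | O[C@@H]1Cc2c(OCc3ccccc3)cc(OCc3ccccc3)cc2O[C@@H]1c1cc(OCc2ccccc2)c(OCc2ccccc2)c(OCc2ccccc2)c1
F2 | step 10 | 8-bromo-penta-O-benzyl-(−)-epigallocatechin | O[C@@H]1Cc2c(OCc3ccccc3)cc(OCc3ccccc3)c(Br)c2O[C@@H]1c1cc(OCc2ccccc2)c(OCc2ccccc2)c(OCc2ccccc2)c1
F3 | step 10 | 8-bromo-3-O-triethylsilyl-penta-O-benzyl-(−)-epigallocatechin | CC[Si](CC)(CC)O[C@@H]1Cc2c(OCc3ccccc3)cc(OCc3ccccc3)c(Br)c2O[C@@H]1c1cc(OCc2ccccc2)c(OCc2ccccc2)c(OCc2ccccc2)c1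
F4 | step 10 | C4 tertiary carbinol from the 8-lithio derivative of F3 and ketone 3 (C4 epimers not distinguished) | CC[Si](CC)(CC)O[C@@H]1Cc2c(OCc3ccccc3)cc(OCc3ccccc3)c(C3(O)c4ccc(OCc5ccccc5)cc4O[C@H](c4cc(OCc5ccccc5)c(OCc5ccccc5)c(OCc5ccccc5)c4)[C@H]3O[Si](C)(C)C(C)(C)C)c2O[C@@H]1c1cc(OCc2ccccc2)c(OCc2ccccc2)c(OCc2ccccc2)c1
F5 | step 10 | upper-3-O-TBS nona-O-benzyl robinetinidol-(4β→8)-epigallocatechin (lower 3-OH free) | O[C@@H]1Cc2c(OCc3ccccc3)cc(OCc3ccccc3)c([C@H]3c4ccc(OCc5ccccc5)cc4O[C@H](c4cc(OCc5ccccc5)c(OCc5ccccc5)c(OCc5ccccc5)c4)[C@H]3O[Si](C)(C)C(C)(C)C)c2O[C@@H]1c1cc(OCc2ccccc2)c(OCc2ccccc2)c(OCc2ccccc2)c1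
F6 | step 5 | (2R,3S,4R)-7-(benzyloxy)-2-[3,4,5-tris(benzyloxy)phenyl]chroman-3,4-diol (major 3,4-trans epimer) | O[C@@H]1c2ccc(OCc3ccccc3)cc2O[C@H](c2cc(OCc3ccccc3)c(OCc3ccccc3)c(OCc3ccccc3)c2)[C@H]1O
F7 | step 5 | 3,5-bis(benzyloxy)-2-{(2R,3S,4R)-7-(benzyloxy)-3-hydroxy-2-[3,4,5-tris(benzyloxy)phenyl]chroman-4-yl}phenol (3,4-cis) | Oc1cc(OCc2ccccc2)cc(OCc2ccccc2)c1[C@H]1c2ccc(OCc3ccccc3)cc2O[C@H](c2cc(OCc3ccccc3)c(OCc3ccccc3)c(OCc3ccccc3)c2)[C@H]1O
F8 | step 5 | bis-TBS ether of F7 (aryl and 3-O silyl ethers) | CC(C)(C)[Si](C)(C)Oc1cc(OCc2ccccc2)cc(OCc2ccccc2)c1[C@H]1c2ccc(OCc3ccccc3)cc2O[C@H](c2cc(OCc3ccccc3)c(OCc3ccccc3)c(OCc3ccccc3)c2)[C@H]1O[Si](C)(C)C(C)(C)C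
F9 | step 4 | 2-bromo-3,5-bis(benzyloxy)phenol | Oc1cc(OCc2ccccc2)cc(OCc2ccccc2)c1Br
F10 | step 4 | 2-bromo-1,5-bis(benzyloxy)-3-(methoxymethoxy)benzene | COCOc1cc(OCc2ccccc2)cc(OCc2ccccc2)c1Br
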